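**Plan**

1. Chromene numbering (O1, C2, C3, C4, C4a, C5–C8, C8a) is used for both halves: chromene A is the dimethoxy half, chromene B the acetyl dihydroxy half. The retrosynthesis first cuts C4–C3 and O1–C2 in the pyran ring of chromene A, giving salicylaldehyde 11 and (2-methylprop-1-en-1-yl)boronic acid 12.
2. It then cuts the bond from the CH(CH3) bridge carbon to C6 of chromene B (giving ortho-hydroxystyrene 9 and chromene 6), and last the pyran ring of chromene B (back to a para-protected trihydroxyacetophenone and prenal).
3. Forward order: chromene B (steps 1–3), arene A as a formylated ortho-hydroxystyrene (steps 4–5), union at the bridge (step 6), pyran ring of chromene A last (step 7).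
4. The single (R) centre is set in step 6 by a chiral phosphoric acid acting on an ortho-quinone methide; step 7 is acid-free and leaves it untouched.
5. Enabling feature: in ring A the phenolic O1 on C8a is ortho to C4a, which carries C4 as an aldehyde. This salicylaldehyde pair lets O1 hold boron for alkenyl transfer to C4 and then become the carbonyl of an ortho-quinone methide whose gem-dimethyl terminus C2 closes back on O1.

Key step: step 7

Assumption: TRIP in step 6 is defined as the enantiomer that gives the (R)-product; both enantiomers of the catalyst are commercially available.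

**Route**

Step 1
Reactants: 1 1-(2,4,6-trihydroxyphenyl)ethan-1-one (anhydrous)
Product: 2 1-[2,6-dihydroxy-4-(methoxymethoxy)phenyl]ethan-1-one
Conditions: MOMCl (1.05 equiv), i-Pr2NEt (1.2 equiv), THF, 0 °C
Reagents that add atoms: chloromethyl methyl ether (MOMCl), COCCl
Why: The 4-hydroxyl is the most acidic and is not chelated to the acetyl carbonyl, so one equivalent of MOMCl under mild base should alkylate it first (Williamson-type O-alkylation), and the symmetric product removes any later regiochemical choice on ring B.

Step 2
Reactants: 2 1-[2,6-dihydroxy-4-(methoxymethoxy)phenyl]ethan-1-one; 3 3-methylbut-2-enal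
Product: 5 1-[7-hydroxy-5-(methoxymethoxy)-2,2-dimethyl-2H-chromen-8-yl]ethan-1-one, via dienone 4 (not isolated)
Conditions: 3 (1.1 equiv), ethylenediammonium diacetate (20 mol%), toluene, 110 °C
Reagents that add atoms: none
Why: Amine-catalysed Knoevenagel-type condensation of the enal at the ring carbon between a free hydroxyl and the MOM ether gives 4, whose oxa-6π electrocyclisation can close only on the hydroxyl ortho to the acetyl group because the para oxygen is blocked (phenol–enal chromenylation); the two ortho hydroxyls are equivalent by symmetry, so one regioisomer should form.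

Step 3
Reactants: 5 1-[7-hydroxy-5-(methoxymethoxy)-2,2-dimethyl-2H-chromen-8-yl]ethan-1-one
Product: 6 1-(5,7-dihydroxy-2,2-dimethyl-2H-chromen-8-yl)ethan-1-one
Conditions: 3 M aq HCl, MeOH, 40 °C
Reagents that add atoms: none
Why: Acid-catalysed acetal exchange with methanol cleaves the MOM ether, while the 2,2-dimethylchromene and the aryl ketone are expected to tolerate these mild conditions.

Step 4
Reactants: 7 2-hydroxy-4,6-dimethoxybenzaldehyde
Product: 8 2-ethenyl-3,5-dimethoxyphenol
Conditions: Ph3PCH3Br (1.5 equiv), KOtBu (2.6 equiv), THF, 0 °C to rt; aq NH4Cl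
Reagents that add atoms: methyltriphenylphosphonium bromide, C[P+](c1ccccc1)(c1ccccc1)c1ccccc1.[Br-]
Why: Wittig methylenation with one extra equivalent of base to cover the phenol should give the ortho-hydroxystyrene; no stereocentre is formed.

Step 5
Reactants: 8 2-ethenyl-3,5-dimethoxyphenol
Product: 9 3-ethenyl-2-hydroxy-4,6-dimethoxybenzaldehyde
Conditions: MgCl2 (2 equiv), Et3N (2 equiv), (CH2O)n (3 equiv), THF, 65 °C; cold 1 M HCl
Reagents that add atoms: paraformaldehyde (as formaldehyde), C=O
Why: In the Casnati–Skattebøl ortho-formylation the chloromagnesium phenoxide (ArOMgCl) delivers formaldehyde through a six-membered chelate to the only free position ortho to the hydroxyl, and hydride transfer to a second formaldehyde gives the aldehyde; the position between the two methoxy groups is not reached by this mechanism.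

Step 6
Reactants: 6 1-(5,7-dihydroxy-2,2-dimethyl-2H-chromen-8-yl)ethan-1-one; 9 3-ethenyl-2-hydroxy-4,6-dimethoxybenzaldehyde
Product: 11 3-[(1R)-1-(8-acetyl-5,7-dihydroxy-2,2-dimethyl-2H-chromen-6-yl)ethyl]-2-hydroxy-4,6-dimethoxybenzaldehyde, via ortho-quinone methide 10 (not isolated)
Conditions: TRIP [3,3'-bis(2,4,6-triisopropylphenyl)-1,1'-binaphthyl-2,2'-diyl hydrogen phosphate] (10 mol%, used as whichever enantiomer delivers (R)-11), 6 (1.5 equiv), CH2Cl2–toluene, 4 Å MS, −20 °C, slow addition of 9
Reagents that add atoms: none
Why: Chiral phosphoric acid-catalysed hydroarylation of an ortho-hydroxystyrene (asymmetric Friedel–Crafts addition to an ortho-quinone methide): protonation of the vinyl terminus gives 10 hydrogen-bonded to the phosphate, which also binds a phenolic hydroxyl of 6 and guides its only unsubstituted ring carbon to one face of the ethylidene carbon, so the (R)-centre should be set under catalyst control with Markovnikov regiochemistry dictated by the oxygen-stabilised benzylic cation.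

Step 7
Reactants: 11 3-[(1R)-1-(8-acetyl-5,7-dihydroxy-2,2-dimethyl-2H-chromen-6-yl)ethyl]-2-hydroxy-4,6-dimethoxybenzaldehyde; 12 (2-methylprop-1-en-1-yl)boronic acid
Product: 15 1-{6-[(1R)-1-(5,7-dimethoxy-2,2-dimethyl-2H-chromen-8-yl)ethyl]-5,7-dihydroxy-2,2-dimethyl-2H-chromen-8-yl}ethan-1-one (target CNP0184118.2), via allylic dibenzylamine 13 (not isolated), via vinyl ortho-quinone methide 14 (not isolated)
Conditions: 12 (2.5 equiv), Bn2NH (0.3 equiv), 1,4-dioxane, 70 °C
Reagents that add atoms: none
Why: Dibenzylamine condenses with the aldehyde to an iminium ion, the neighbouring phenolic O1 binds 12 as a tetracoordinate boronate that hands its alkenyl group intramolecularly to C4 (C4–C3 bond, amine 13), and the electron-rich ring then expels the amine to give ortho-quinone methide 14, which closes to the chromene and frees the catalyst. The closest known reaction type is the amine-catalysed Petasis borono-Mannich condensation of salicylaldehydes with alkenylboronic acids to 2H-chromenes. The pyran ring of chromene A closes by a thermal disrotatory oxa-6π electrocyclisation of the (Z)-1-oxatriene in 14, which forms O1–C2 and leaves C3=C4 as the new double bond. No new stereocentre remains, since C2 carries two methyl groups and the amine-bearing carbon of 13 is planarised on elimination, and the (R)-bridge centre is not touched because no acid is present and O1 ends as an ether. The step needs chemoselectivity for the aldehyde–phenol pair and a single direction of closure: only a phenol ortho to the iminium can deliver the alkenyl group, chromene B has neither an aldehyde nor a free ring position, its hydroxyls and ketone bind boron only reversibly (hence the excess of 12), and C4 has O1 as its only free ortho oxygen, the other neighbour being the C5 methoxy group.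

**Compound list**

1 | 1-(2,4,6-trihydroxyphenyl)ethan-1-one | CC(=O)c1c(O)cc(O)cc1O | starting material
2 | 1-[2,6-dihydroxy-4-(methoxymethoxy)phenyl]ethan-1-one | CC(=O)c1c(O)cc(OCOC)cc1O | intermediate
3 | 3-methylbut-2-enal (prenal) | CC(C)=CC=O | starting material
4 | (6Z)-2-acetyl-3-hydroxy-5-(methoxymethoxy)-6-(3-methylbut-2-en-1-ylidene)cyclohexa-2,4-dien-1-one (not isolated) | CC(=O)C1=C(O)C=C(OCOC)/C(=C/C=C(C)C)C1=O | intermediate
5 | 1-[7-hydroxy-5-(methoxymethoxy)-2,2-dimethyl-2H-chromen-8-yl]ethan-1-one | CC(=O)c1c(O)cc(OCOC)c2C=CC(C)(C)Oc12 | intermediate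
6 | 1-(5,7-dihydroxy-2,2-dimethyl-2H-chromen-8-yl)ethan-1-one | CC(=O)c1c(O)cc(O)c2C=CC(C)(C)Oc12 | intermediate
7 | 2-hydroxy-4,6-dimethoxybenzaldehyde | COc1cc(OC)c(C=O)c(O)c1 | starting material
8 | 2-ethenyl-3,5-dimethoxyphenol | COc1cc(OC)c(C=C)c(O)c1 | intermediate
9 | 3-ethenyl-2-hydroxy-4,6-dimethoxybenzaldehyde | COc1cc(OC)c(C=C)c(O)c1C=O | intermediate
10 | (5Z)-5-ethylidene-2,4-dimethoxy-6-oxocyclohexa-1,3-diene-1-carbaldehyde (not isolated; drawn as the Z isomer, methyl on the carbonyl side) | C/C=C1\C(=O)C(C=O)=C(OC)C=C1OC | intermediate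
11 | 3-[(1R)-1-(8-acetyl-5,7-dihydroxy-2,2-dimethyl-2H-chromen-6-yl)ethyl]-2-hydroxy-4,6-dimethoxybenzaldehyde | COc1cc(OC)c([C@H](C)c2c(O)c3c(c(C(C)=O)c2O)OC(C)(C)C=C3)c(O)c1C=O | intermediate
12 | (2-methylprop-1-en-1-yl)boronic acid | CC(C)=CB(O)O | starting material
13 | 1-{6-[(1R)-1-{3-[1-(dibenzylamino)-3-methylbut-2-en-1-yl]-2-hydroxy-4,6-dimethoxyphenyl}ethyl]-5,7-dihydroxy-2,2-dimethyl-2H-chromen-8-yl}ethan-1-one (not isolated; both epimers at the amine-bearing carbon) | COc1cc(OC)c([C@H](C)c2c(O)c3c(c(C(C)=O)c2O)OC(C)(C)C=C3)c(O)c1C(C=C(C)C)N(Cc1ccccc1)Cc1ccccc1 | intermediate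
14 | 1-{6-[(1R)-1-[(5Z)-2,4-dimethoxy-5-(3-methylbut-2-en-1-ylidene)-6-oxocyclohexa-1,3-dien-1-yl]ethyl]-5,7-dihydroxy-2,2-dimethyl-2H-chromen-8-yl}ethan-1-one (not isolated) | COC1=CC(OC)=C([C@H](C)c2c(O)c3c(c(C(C)=O)c2O)OC(C)(C)C=C3)C(=O)/C1=C\C=C(C)C | intermediate
15 | 1-{6-[(1R)-1-(5,7-dimethoxy-2,2-dimethyl-2H-chromen-8-yl)ethyl]-5,7-dihydroxy-2,2-dimethyl-2H-chromen-8-yl}ethan-1-one | COc1cc(OC)c([C@H](C)c2c(O)c3c(c(C(C)=O)c2O)OC(C)(C)C=C3)c2c1C=CC(C)(C)O2 | target

**Step count and risks**

Total step count: 7. Longest linear sequence: 5 steps (1 → 2 → 5 → 6 → 11 → 15); the arene A branch (7 → 8 → 9) joins at step 6.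

Steps most likely to fail, most serious first:

Step 6. The intramolecular hydrogen bond of the salicylaldehyde in 9 may compete with catalyst binding and lower the facial selectivity, and self-addition of 9 may compete with capture by 6. The fallback gives up catalyst control in favour of resolution. It sets out from 6 and 9: the coupling is run with an achiral acid (diphenyl phosphate, CH2Cl2, 0 °C) to give racemic 3-[1-(8-acetyl-5,7-dihydroxy-2,2-dimethyl-2H-chromen-6-yl)ethyl]-2-hydroxy-4,6-dimethoxybenzaldehyde F1. The enantiomers are then separated by preparative chromatography on a chiral stationary phase (supercritical CO2/MeOH), and the (R)-enantiomer collected is compound 11, where the route resumes.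

Step 7. Boron may be held by the hydroxyl–ketone chelate of ring B, so that transfer of the β,β-disubstituted alkenyl group to the iminium carbon stalls, or amine loss from 13 may be slow at a temperature the bridge tolerates. The fallback closes the pyran ring without boron and without the aldehyde. It sets out from 6 and 8: the non-formylated styrene 8 is coupled with 6 under the phosphoric acid conditions of step 6 (TRIP of the sense that furnishes the (R)-product) to give 1-{5,7-dihydroxy-6-[(1R)-1-(2-hydroxy-4,6-dimethoxyphenyl)ethyl]-2,2-dimethyl-2H-chromen-8-yl}ethan-1-one F2. Classical phenol–enal chromenylation of F2 with prenal 3 (ethylenediammonium diacetate, toluene, 80 °C) then condenses at the only free carbon ortho to a hydroxyl and closes by oxa-6π electrocyclisation, coming back to the route at target 15.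

Step 5. Formaldehyde may attack the electron-rich vinyl terminus, or the styrene may oligomerise during the hot formylation. The fallback installs the vinyl group after the aldehyde is already in place. It sets out from 7: iodination ortho to the free hydroxyl (benzyltrimethylammonium dichloroiodate, NaHCO3, CH2Cl2–MeOH, rt) gives 2-hydroxy-3-iodo-4,6-dimethoxybenzaldehyde F3. Suzuki–Miyaura vinylation of F3 (potassium vinyltrifluoroborate, PdCl2(dppf), Cs2CO3, THF–H2O, 70 °C) comes back to the route at compound 9.

**Further compounds**

F1 | step 6 | racemic 3-[1-(8-acetyl-5,7-dihydroxy-2,2-dimethyl-2H-chromen-6-yl)ethyl]-2-hydroxy-4,6-dimethoxybenzaldehyde | COc1cc(OC)c(C(C)c2c(O)c3c(c(C(C)=O)c2O)OC(C)(C)C=C3)c(O)c1C=O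
F2 | step 7 | 1-{5,7-dihydroxy-6-[(1R)-1-(2-hydroxy-4,6-dimethoxyphenyl)ethyl]-2,2-dimethyl-2H-chromen-8-yl}ethan-1-one | COc1cc(OC)c([C@H](C)c2c(O)c3c(c(C(C)=O)c2O)OC(C)(C)C=C3)c(O)c1
F3 | step 5 | 2-hydroxy-3-iodo-4,6-dimethoxybenzaldehyde | COc1cc(OC)c(I)c(O)c1C=O
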